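**Plan** (isoquinoline atoms unprimed, naphthalene atoms primed)
1. Cuts, in retrosynthetic order: O–CH3 at C8 (back to the C8 acetate); C8–C8a (opens the benzo ring of the isoquinoline to a 2-naphthyl-4-pyridylbut-2-enoic acid); the C6=C7 unsaturation; C6–C7 (arylacetate plus 4-vinylpyridine); C7–C1' (zinc enolate plus 1-bromonaphthalene); C3'–C4' and C1'–C8a' of the methyl-bearing naphthalene ring.
2. Enabling feature: with C8–C8a cut, N2, C1, C3, C4, C4a and C8a with their two methyls form a 2,6-dimethylpyridin-4-yl ring. Its C3 and C5 are exchanged by the mirror plane through N and C4, so whichever bonds to C8 becomes C8a, its methyl-bearing neighbour becomes C1 (peri to the C8 oxygen), and no regiochemical question arises.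
3. Forward: the methyl-bearing naphthalene ring is annulated onto a benzamide, the acetate chain is attached at C1', and the intact pyridine ring is joined through C6–C7. The benzo ring of the isoquinoline closes last by a dienylketene electrocyclization; deacetylation and O-methylation finish.
4. Stereochemistry: the target has no stereocentre. The sp3 centres met on the way are racemic and are erased, the alkene geometry of the acid is lost in the key step, and C7–C1' becomes a hindered axis only on aromatization.

Key step: step 10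

Assumption: the target SMILES fixes no configuration at the C7–C1' axis, so the rotationally hindered biaryl is prepared as the racemate.

**Step 1**
Reactants: 1 N,N-diethyl-2-methoxybenzamide; 2 3-bromo-2-methylprop-1-ene (methallyl bromide)
Product: 5 N,N-diethyl-2-methoxy-6-(2-methylprop-2-en-1-yl)benzamide, via 6-lithiobenzamide 3 (not isolated), via arylmagnesium bromide 4 (not isolated)
Conditions: s-BuLi, TMEDA, THF, −78 °C; MgBr2·OEt2, −78 to 0 °C; 2, 0 °C to rt
Reagents that add atoms: none
Why: Directed ortho-metalation, in which the tertiary amide outranks the methoxy group as director so lithium enters at C6, and lithium-to-magnesium exchange gives a softer aryl nucleophile that 2 should allylate cleanly.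

**Step 2**
Reactants: 5 N,N-diethyl-2-methoxy-6-(2-methylprop-2-en-1-yl)benzamide
Product: 7 8-methoxy-3-methylnaphthalen-1-ol, via 2H-naphthalen-1-one tautomer 6 (not isolated)
Conditions: LiN(i-Pr)2 (2.2 equiv), THF, −78 °C to rt; then 1 M HCl
Reagents that add atoms: none
Why: Anionic annulation of an ortho-allylbenzamide (Snieckus naphthol synthesis), in which the base removes a benzylic-allylic proton, the far end of the allyl anion is acylated by the amide carbonyl with loss of diethylamide, and ketone 6 tautomerizes to the naphthol.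

**Step 3**
Reactants: 7 8-methoxy-3-methylnaphthalen-1-ol
Product: 8 1,8-dimethoxy-3-methylnaphthalene
Conditions: MeI, K2CO3, DMF, 40 °C
Reagents that add atoms: iodomethane CI
Why: Williamson O-methylation of a naphthol, with the polar aprotic solvent breaking the peri hydrogen bond to the C8 methoxy group.

**Step 4**
Reactants: 8 1,8-dimethoxy-3-methylnaphthalene
Product: 9 1-bromo-4,5-dimethoxy-2-methylnaphthalene
Conditions: NBS (1.0 equiv), MeCN, 0 °C to rt, dark
Reagents that add atoms: N-bromosuccinimide O=C1CCC(=O)N1Br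
Why: Electrophilic aromatic bromination, directed to C4 of 8 because it is para to the C1 methoxy group and ortho to the methyl group and so is more activated than C5, while the polar solvent and darkness suppress benzylic radical bromination.

**Step 5**
Reactants: 9 1-bromo-4,5-dimethoxy-2-methylnaphthalene; 10 (2-tert-butoxy-2-oxoethyl)zinc chloride (commercial solution)
Product: 11 tert-butyl 2-(4,5-dimethoxy-2-methylnaphthalen-1-yl)acetate
Conditions: Pd(dba)2 (5 mol%), P(t-Bu)3 (6 mol%), THF, 65 °C
Reagents that add atoms: none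
Why: Palladium-catalysed α-arylation of a zinc ester enolate (Reformatsky–Negishi coupling), in which the bulky electron-rich phosphine drives oxidative addition of zerovalent palladium into the flanked C–Br bond and the small sp3 partner forms the future axis bond C7–C1' while it is still uncrowded.

**Step 6**
Reactants: 12 4-bromo-2,6-dimethylpyridine; 13 4,4,5,5-tetramethyl-2-vinyl-1,3,2-dioxaborolane
Product: 14 4-ethenyl-2,6-dimethylpyridine
Conditions: PdCl2(dppf) (3 mol%), K2CO3, dioxane/H2O, 85 °C
Reagents that add atoms: none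
Why: Suzuki–Miyaura vinylation, helped by the ready oxidative addition of a 4-bromopyridine and by the two flanking methyls that keep the nitrogen off the catalyst.

**Step 7**
Reactants: 11 tert-butyl 2-(4,5-dimethoxy-2-methylnaphthalen-1-yl)acetate; 14 4-ethenyl-2,6-dimethylpyridine
Product: 15 tert-butyl 2-(4,5-dimethoxy-2-methylnaphthalen-1-yl)-4-(2,6-dimethylpyridin-4-yl)butanoate (racemic)
Conditions: KOt-Bu (0.2 equiv), t-BuOH/THF, 50 °C, slow addition of 14
Reagents that add atoms: none
Why: Pyridylethylation (Michael addition to a 4-vinylpyridine), in which the α-deprotonated arylacetate adds to the terminal vinyl carbon to form C6–C7 and t-BuOH protonates the resulting para-azabenzylic carbanion and returns the base; the new centre is racemic and is removed in step 8.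

**Step 8**
Reactants: 15 tert-butyl 2-(4,5-dimethoxy-2-methylnaphthalen-1-yl)-4-(2,6-dimethylpyridin-4-yl)butanoate
Product: 18 tert-butyl (E)-2-(4,5-dimethoxy-2-methylnaphthalen-1-yl)-4-(2,6-dimethylpyridin-4-yl)but-2-enoate, via α-phenylselanyl ester 16 (not isolated), via selenoxide 17 (not isolated)
Conditions: LiN(i-Pr)2, THF, −78 °C; PhSeBr, −78 °C; crude 16, 30% H2O2 (excess), pyridine, CH2Cl2, 0 °C to rt
Reagents that add atoms: none
Why: Ester α-selenenylation followed by selenoxide syn-elimination, in which only the ester α-proton is acidic enough for the amide base at −78 °C and the only β-hydrogens of 17 sit on C6, so one regioisomer is possible; the E geometry (twisted naphthyl cis to the CH2 group) should prevail and has no bearing on step 10.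

**Step 9**
Reactants: 18 tert-butyl (E)-2-(4,5-dimethoxy-2-methylnaphthalen-1-yl)-4-(2,6-dimethylpyridin-4-yl)but-2-enoate
Product: 19 (E)-2-(4,5-dimethoxy-2-methylnaphthalen-1-yl)-4-(2,6-dimethylpyridin-4-yl)but-2-enoic acid
Conditions: CF3CO2H, CH2Cl2, rt; isolation at pH 6
Reagents that add atoms: none
Why: Acidolysis of a tert-butyl ester by loss of isobutene, which is indifferent to the crowding around the carboxyl carbon and, being non-basic, should leave the double bond in place.

**Step 10**
Reactants: 19 (E)-2-(4,5-dimethoxy-2-methylnaphthalen-1-yl)-4-(2,6-dimethylpyridin-4-yl)but-2-enoic acid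
Product: 24 7-(4,5-dimethoxy-2-methylnaphthalen-1-yl)-1,3-dimethylisoquinolin-8-yl acetate, via mixed anhydride 20 (not isolated), via Z-dienylketene 21 (not isolated), via 8aH-isoquinolin-8-one 22 (not isolated), via isoquinolin-8-ol 23 (not isolated)
Conditions: Ac2O (solvent), NaOAc (3 equiv), reflux (about 140 °C), N2
Reagents that add atoms: acetic anhydride CC(=O)OC(C)=O
Why: Ac2O converts 19 into mixed anhydride 20, acetate removes a C5 proton (para-pyridylic and vinylogous to the anhydride carbonyl), and expulsion of acetate leaves dienylketene 21, whose ketene C7=C8, alkene C5=C6 and pyridine C4a=C8a bonds make up a six-electron hexatriene. Thermal disrotatory 6π electrocyclization bonds C8 to C8a and closes the six-membered benzo ring as dienone 22, loss of the C8a proton rearomatizes both rings to phenol 23, and acetylation by the solvent to 24 makes the sequence irreversible. The closest known reaction type is the Ac2O/NaOAc cyclization of 4-arylbut-3-enoic acids and Stobbe half-acids to 1-naphthyl acetates, and dienylketene closure onto a pyridine ring has its counterpart in the thermal ring expansion of pyridyl-substituted cyclobutenones. Only the ketene with the pyridyl group and C7 cis on C5=C6 can close, and it stays available because ketene formation is reversible and the C5-deprotonated form of 20 can rotate about C5–C6, so trans material drains through 21 just as E-styrylacetic acids do in the parent reaction. Site selectivity is settled by symmetry, since C3 and C5 of the 2,6-dimethylpyridin-4-yl ring are equivalent and either closure puts a methyl at C1 peri to the C8 oxygen, while the flanking methyls hinder N-acylation and the acid-free medium offers no acylium ion for Friedel–Crafts attack at the peri C8' of the naphthalene. The only new stereocentre, C8a of 22, is lost at once, and C7 carries the naphthyl group as a planar ketene carbon, so the crowded C7–C1' axis appears only on aromatization and is racemic.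

**Step 11**
Reactants: 24 7-(4,5-dimethoxy-2-methylnaphthalen-1-yl)-1,3-dimethylisoquinolin-8-yl acetate
Product: 23 7-(4,5-dimethoxy-2-methylnaphthalen-1-yl)-1,3-dimethylisoquinolin-8-ol
Conditions: K2CO3 (0.2 equiv), MeOH, rt
Reagents that add atoms: none
Why: Base-catalysed transesterification (methanolysis) of an aryl acetate, whose good phenoxide leaving group makes cleavage easy although the oxygen is flanked, and nothing else in the molecule is base-labile.

**Step 12**
Reactants: 23 7-(4,5-dimethoxy-2-methylnaphthalen-1-yl)-1,3-dimethylisoquinolin-8-ol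
Product: 25 7-(4,5-dimethoxy-2-methylnaphthalen-1-yl)-8-methoxy-1,3-dimethylisoquinoline (target)
Conditions: MeI (1.1 equiv), Cs2CO3, DMF, rt
Reagents that add atoms: iodomethane CI
Why: Williamson O-methylation, in which the loosely paired caesium phenoxide should outrun the ring nitrogen, itself shielded by the C1 and C3 methyls, so a slight excess of MeI ends up on oxygen.

**Compound list**
1 | N,N-diethyl-2-methoxybenzamide | CCN(CC)C(=O)c1ccccc1OC | starting material
2 | 3-bromo-2-methylprop-1-ene | CC(=C)CBr | starting material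
3 | [2-(diethylcarbamoyl)-3-methoxyphenyl]lithium | CCN(CC)C(=O)c1c([Li])cccc1OC | intermediate
4 | [2-(diethylcarbamoyl)-3-methoxyphenyl]magnesium bromide | CCN(CC)C(=O)c1c([Mg]Br)cccc1OC | intermediate
5 | N,N-diethyl-2-methoxy-6-(2-methylprop-2-en-1-yl)benzamide | CCN(CC)C(=O)c1c(CC(C)=C)cccc1OC | intermediate
6 | 8-methoxy-3-methyl-2H-naphthalen-1-one | O=C1CC(C)=Cc2cccc(OC)c12 | intermediate
7 | 8-methoxy-3-methylnaphthalen-1-ol | Cc1cc(O)c2c(OC)cccc2c1 | intermediate
8 | 1,8-dimethoxy-3-methylnaphthalene | Cc1cc(OC)c2c(OC)cccc2c1 | intermediate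
9 | 1-bromo-4,5-dimethoxy-2-methylnaphthalene | Cc1cc(OC)c2c(OC)cccc2c1Br | intermediate
10 | (2-tert-butoxy-2-oxoethyl)zinc chloride | CC(C)(C)OC(=O)C[Zn]Cl | starting material
11 | tert-butyl 2-(4,5-dimethoxy-2-methylnaphthalen-1-yl)acetate | CC(C)(C)OC(=O)Cc1c(C)cc(OC)c2c(OC)cccc12 | intermediate
12 | 4-bromo-2,6-dimethylpyridine | Cc1cc(Br)cc(C)n1 | starting material
13 | 4,4,5,5-tetramethyl-2-vinyl-1,3,2-dioxaborolane | C=CB1OC(C)(C)C(C)(C)O1 | starting material
14 | 4-ethenyl-2,6-dimethylpyridine | C=Cc1cc(C)nc(C)c1 | intermediate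
15 | tert-butyl 2-(4,5-dimethoxy-2-methylnaphthalen-1-yl)-4-(2,6-dimethylpyridin-4-yl)butanoate (racemic) | CC(C)(C)OC(=O)C(CCc1cc(C)nc(C)c1)c1c(C)cc(OC)c2c(OC)cccc12 | intermediate
16 | tert-butyl 2-(4,5-dimethoxy-2-methylnaphthalen-1-yl)-4-(2,6-dimethylpyridin-4-yl)-2-(phenylselanyl)butanoate (racemic) | CC(C)(C)OC(=O)C(CCc1cc(C)nc(C)c1)([Se]c1ccccc1)c1c(C)cc(OC)c2c(OC)cccc12 | intermediate
17 | tert-butyl 2-(4,5-dimethoxy-2-methylnaphthalen-1-yl)-4-(2,6-dimethylpyridin-4-yl)-2-(phenylseleninyl)butanoate (stereoisomer mixture) | CC(C)(C)OC(=O)C(CCc1cc(C)nc(C)c1)([Se](=O)c1ccccc1)c1c(C)cc(OC)c2c(OC)cccc12 | intermediate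
18 | tert-butyl (E)-2-(4,5-dimethoxy-2-methylnaphthalen-1-yl)-4-(2,6-dimethylpyridin-4-yl)but-2-enoate | CC(C)(C)OC(=O)/C(=C/Cc1cc(C)nc(C)c1)c1c(C)cc(OC)c2c(OC)cccc12 | intermediate
19 | (E)-2-(4,5-dimethoxy-2-methylnaphthalen-1-yl)-4-(2,6-dimethylpyridin-4-yl)but-2-enoic acid | OC(=O)/C(=C/Cc1cc(C)nc(C)c1)c1c(C)cc(OC)c2c(OC)cccc12 | intermediate
20 | acetic (E)-2-(4,5-dimethoxy-2-methylnaphthalen-1-yl)-4-(2,6-dimethylpyridin-4-yl)but-2-enoic anhydride | CC(=O)OC(=O)/C(=C/Cc1cc(C)nc(C)c1)c1c(C)cc(OC)c2c(OC)cccc12 | intermediate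
21 | (3Z)-2-(4,5-dimethoxy-2-methylnaphthalen-1-yl)-4-(2,6-dimethylpyridin-4-yl)buta-1,3-dien-1-one | O=C=C(/C=C\c1cc(C)nc(C)c1)c1c(C)cc(OC)c2c(OC)cccc12 | intermediate
22 | 7-(4,5-dimethoxy-2-methylnaphthalen-1-yl)-1,3-dimethyl-8aH-isoquinolin-8-one (racemic) | O=C1C(c3c(C)cc(OC)c4c(OC)cccc34)=CC=C2C=C(C)N=C(C)C12 | intermediate
23 | 7-(4,5-dimethoxy-2-methylnaphthalen-1-yl)-1,3-dimethylisoquinolin-8-ol | Oc1c(-c2c(C)cc(OC)c3c(OC)cccc23)ccc2cc(C)nc(C)c12 | intermediate
24 | 7-(4,5-dimethoxy-2-methylnaphthalen-1-yl)-1,3-dimethylisoquinolin-8-yl acetate | CC(=O)Oc1c(-c2c(C)cc(OC)c3c(OC)cccc23)ccc2cc(C)nc(C)c12 | intermediate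
25 | 7-(4,5-dimethoxy-2-methylnaphthalen-1-yl)-8-methoxy-1,3-dimethylisoquinoline | COc1c(-c2c(C)cc(OC)c3c(OC)cccc23)ccc2cc(C)nc(C)c12 | target

**Step count and risks**
Total: 12 steps. Longest linear sequence: 11 steps (steps 1–5 and 7–12, from 1).

Step 10 is the step most likely to fail. The ketene may be lost to oligomerization or to re-addition of acetate faster than it can dearomatize the pyridine ring, or the exchange between the trans and cis forms at C5=C6 may be too slow. The fallback gives up the closure onto the pyridine and builds the pyridine ring last; it sets out from 9 and comes back at 25.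
- Bromine–lithium exchange (n-BuLi, THF, −78 °C) gives (4,5-dimethoxy-2-methylnaphthalen-1-yl)lithium F1. B(Oi-Pr)3 and acidic work-up turn it into (4,5-dimethoxy-2-methylnaphthalen-1-yl)boronic acid F2.
- Suzuki–Miyaura coupling with purchasable 1-(3-bromo-2-methoxyphenyl)ethan-1-one (Pd(OAc)2, SPhos, K3PO4, toluene/H2O, 100 °C) gives 1-[3-(4,5-dimethoxy-2-methylnaphthalen-1-yl)-2-methoxyphenyl]ethan-1-one F3.
- NH2OH·HCl and NaOAc in EtOH give (E)-1-[3-(4,5-dimethoxy-2-methylnaphthalen-1-yl)-2-methoxyphenyl]ethan-1-one oxime F4.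
- Oxime-directed C–H activation with trivalent rhodium ([Cp*RhCl2]2, CsOAc, MeOH, 60–80 °C) at the only free ortho carbon, with isopropenyl acetate as a propyne equivalent, builds N2–C3–C4 and gives 25 directly.

Step 8 comes second. Deprotonation may be incomplete or may stray to the pyridine methyls, the crowded fully substituted α-carbon may capture the selenium electrophile slowly, and the pyridine nitrogen may be oxidized during the peroxide stage. The fallback forms C5–C6 by cross-coupling at the alkene oxidation level and so also bypasses step 7; it sets out from 11 and comes back at 18.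
- Claisen formylation (LiN(i-Pr)2, then ethyl formate, THF, −78 °C to rt) gives tert-butyl 2-(4,5-dimethoxy-2-methylnaphthalen-1-yl)-3-oxopropanoate F5.
- O-Sulfonylation (NaH, PhNTf2, DMF) gives tert-butyl (E)-2-(4,5-dimethoxy-2-methylnaphthalen-1-yl)-3-(trifluoromethylsulfonyloxy)prop-2-enoate F6.
- Separately, LiN(i-Pr)2 metalates 2,4,6-trimethylpyridine at its 4-methyl group to [(2,6-dimethylpyridin-4-yl)methyl]lithium F7. ZnCl2 converts this into [(2,6-dimethylpyridin-4-yl)methyl]zinc chloride F8.
- Negishi coupling of F6 with F8 (Pd(PPh3)4, THF, 50 °C) proceeds with retention of geometry and gives 18.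

Step 5 comes third. Oxidative addition into the electron-rich, doubly flanked C–Br bond may be slow, so that protodebromination of the bromide and self-condensation of the zinc enolate take over. The fallback replaces the coupling by a one-carbon homologation; it sets out from 9 and comes back at 11.
- Magnesium in THF gives (4,5-dimethoxy-2-methylnaphthalen-1-yl)magnesium bromide F9. CO2 followed by aqueous HCl converts it into 4,5-dimethoxy-2-methylnaphthalene-1-carboxylic acid F10.
- Oxalyl chloride with catalytic DMF gives 4,5-dimethoxy-2-methylnaphthalene-1-carbonyl chloride F11, and excess ethereal CH2N2 gives 2-diazo-1-(4,5-dimethoxy-2-methylnaphthalen-1-yl)ethan-1-one F12.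
- Wolff rearrangement in tert-butanol (AgOBz, Et3N, 60 °C) completes the Arndt–Eistert sequence and gives 11.

**Further compounds**
F1 | step 10 | (4,5-dimethoxy-2-methylnaphthalen-1-yl)lithium | [Li]c1c(C)cc(OC)c2c(OC)cccc12
F2 | step 10 | (4,5-dimethoxy-2-methylnaphthalen-1-yl)boronic acid | OB(O)c1c(C)cc(OC)c2c(OC)cccc12
F3 | step 10 | 1-[3-(4,5-dimethoxy-2-methylnaphthalen-1-yl)-2-methoxyphenyl]ethan-1-one | CC(=O)c1cccc(-c2c(C)cc(OC)c3c(OC)cccc23)c1OC
F4 | step 10 | (E)-1-[3-(4,5-dimethoxy-2-methylnaphthalen-1-yl)-2-methoxyphenyl]ethan-1-one oxime | C/C(=N\O)c1cccc(-c2c(C)cc(OC)c3c(OC)cccc23)c1OC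
F5 | step 8 | tert-butyl 2-(4,5-dimethoxy-2-methylnaphthalen-1-yl)-3-oxopropanoate (racemic, largely enolized) | CC(C)(C)OC(=O)C(C=O)c1c(C)cc(OC)c2c(OC)cccc12
F6 | step 8 | tert-butyl (E)-2-(4,5-dimethoxy-2-methylnaphthalen-1-yl)-3-(trifluoromethylsulfonyloxy)prop-2-enoate | CC(C)(C)OC(=O)/C(=C/OS(=O)(=O)C(F)(F)F)c1c(C)cc(OC)c2c(OC)cccc12
F7 | step 8 | [(2,6-dimethylpyridin-4-yl)methyl]lithium | [Li]Cc1cc(C)nc(C)c1
F8 | step 8 | [(2,6-dimethylpyridin-4-yl)methyl]zinc chloride | Cl[Zn]Cc1cc(C)nc(C)c1
F9 | step 5 | (4,5-dimethoxy-2-methylnaphthalen-1-yl)magnesium bromide | Br[Mg]c1c(C)cc(OC)c2c(OC)cccc12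
F10 | step 5 | 4,5-dimethoxy-2-methylnaphthalene-1-carboxylic acid | OC(=O)c1c(C)cc(OC)c2c(OC)cccc12
F11 | step 5 | 4,5-dimethoxy-2-methylnaphthalene-1-carbonyl chloride | ClC(=O)c1c(C)cc(OC)c2c(OC)cccc12
F12 | step 5 | 2-diazo-1-(4,5-dimethoxy-2-methylnaphthalen-1-yl)ethan-1-one | [N-]=[N+]=CC(=O)c1c(C)cc(OC)c2c(OC)cccc12
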